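**Strategy.** With the lactone numbered O1, C2(=O), C3, C4, C5 and the hydroxymethyl carbon C7, the chain C7–C4–C3–C2 is the four carbons of furan. The C4–C5 bond is the link between furan C3 and the carbonyl carbon of a ring B aldehyde, whose oxygen becomes O1. A Paternò–Büchi photocycloaddition of O-acetylvanillin to furan forms C4–C5, a temporary O1–C7 oxetane bond and the C5 stereocentre in one operation. The bicyclic acetal then unfolds to a 1,4-dicarbonyl lactol. The precursor is simply furan plus the acetate-masked ring B aldehyde. Ring A is added late by aldol condensation and face-selective hydrogenation; absolute configuration comes from a salt resolution.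

Key step: step 1

Remark on numbering: positions in the text use the lactone numbering above; systematic names carry their own locants.
Remark on racemates: compounds 3–7 are racemic and are drawn as the enantiomer that is carried forward.
Assumption: the 1-phenylethylamine enantiomer is taken to be the one whose salt with the (2R,3R)-acid is the less soluble diastereomer, and the configuration of the salt is secured by X-ray analysis against the known centre of the amine.

**Route**

Step 1
Reactants: 1 furan; 2 4-acetoxy-3-methoxybenzaldehyde (vanillin acetate)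
Product: 3 rac-(1R,5S,6R)-6-(4-acetoxy-3-methoxyphenyl)-2,7-dioxabicyclo[3.2.0]hept-3-ene (aryl exo)
Conditions: hν (medium-pressure Hg lamp, Pyrex filter, λ > 300 nm), furan as solvent (large excess), degassed, 0 °C
Reagents that add atoms: none
Why: Paternò–Büchi [2+2] photocycloaddition: the n,π* triplet of 2, kept accessible because an acyloxy group is a far weaker π-donor than OH or OR, bonds through oxygen to furan C2 to give a 1,4-biradical (benzylic radical plus oxygen-substituted allyl radical), which after intersystem crossing closes at furan C3. The closest known reaction type is the photocycloaddition of benzaldehyde and other aromatic aldehydes to furan. The one ring closed, the oxetane, forms by recombination of this 1,4-biradical with the C–C bond made last, and it can only be cis-fused to the dihydrofuran. Of the three new stereocentres, the two ring-fusion carbons are fixed by that geometric constraint, and the aryl-bearing carbon (future C5) is set by substrate control, the biradical closing through the conformer that keeps the aryl group on the convex exo face. The step needs O-to-C2/C-to-C3 regioselectivity, secured by the stability of the allylic biradical, and exo selectivity; photo-Fries cleavage of the aryl ester and a second addition to the product enol ether are suppressed by Pyrex-filtered light, which excites only the aldehyde chromophore, and by the large excess of furan. The adduct should form as a racemate with the relative configuration shown.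

Step 2
Reactants: 3 rac-exo photoadduct
Product: 5 rac-(2R,3R)-2-(4-acetoxy-3-methoxyphenyl)-5-hydroxytetrahydrofuran-3-carbaldehyde (4,5-trans lactol aldehyde; anomer mixture), via cis lactol aldehyde 4 (not isolated)
Conditions: 0.05 M HCl (aq), THF, 0 °C → rt; NaHCO3 wash; crude in CH2Cl2, Et3N (1 equiv), rt
Reagents that add atoms: water, O
Why: Acid-catalysed acetal/enol ether hydrolysis opens the strained oxetane at the acetal C–O bond and tautomerises the enol, so the threo hydroxy dialdehyde closes to the five-membered lactol 4 without touching C4 or C5, and enolisation of the formyl-bearing C4 by the non-nucleophilic amine (which spares the acetate) should then equilibrate it to the more stable 4,5-trans lactol under thermodynamic control.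

Step 3
Reactants: 5 rac-trans lactol aldehyde
Product: 6 rac-(2R,3R)-2-(4-acetoxy-3-methoxyphenyl)-5-oxotetrahydrofuran-3-carboxylic acid (trans paraconic acid)
Conditions: CrO3, H2SO4, H2O, acetone, 0 °C; iPrOH quench
Reagents that add atoms: water, O
Why: Jones oxidation takes the aldehyde through its hydrate to the carboxylic acid and the lactol to the γ-lactone in one operation, the aryl acetate being inert to hexavalent chromium and the acidic medium leaving the trans C4/C5 relation in place.

Step 4
Reactants: 6 rac-trans acetoxy acid
Product: 7 rac-(2R,3R)-2-(4-hydroxy-3-methoxyphenyl)-5-oxotetrahydrofuran-3-carboxylic acid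
Conditions: LiOH·H2O (4 equiv), THF/H2O, 0 °C → rt; then 2 M HCl to pH 1
Reagents that add atoms: none
Why: Saponification removes the aryl acetate, which could survive neither the amine resolution nor the later enolate step; any lactone that opens recloses on acidification through the same C5–O1 bond, and C4, being α only to a carboxylate, is not epimerised.

Step 5
Reactants: 7 rac-trans phenol acid
Product: 8 1-phenylethylammonium (2R,3R)-2-(4-hydroxy-3-methoxyphenyl)-5-oxotetrahydrofuran-3-carboxylate
Conditions: 1-phenylethylamine (1 equiv) of the required handedness, EtOH, reflux → rt; recrystallisation from EtOH to constant rotation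
Reagents that add atoms: 1-phenylethylamine, CC(N)c1ccccc1
Why: Classical resolution by diastereomeric salt formation: the two ammonium carboxylates differ in solubility, so fractional crystallisation should give one diastereomer pure without making or breaking any bond at C4 or C5.

Step 6
Reactants: 8 resolved ammonium salt
Product: 10 (4S,5R)-5-(4-hydroxy-3-methoxyphenyl)-4-(hydroxymethyl)dihydrofuran-2(3H)-one, via free acid 9 (not isolated)
Conditions: 1 M HCl/EtOAc partition; then BH3·SMe2 (2 equiv), THF, 0 °C → rt; MeOH quench
Reagents that add atoms: none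
Why: Chemoselective borane reduction: the carboxylic acid is reduced through its acyloxyborane much faster than the lactone, so only C7 becomes the primary alcohol, the phenol merely consuming hydride and neither stereocentre being involved.

Step 7
Reactants: 10 hydroxymethyl lactone
Product: 11 (4S,5R)-4-[(tert-butyldimethylsilyloxy)methyl]-5-[4-(tert-butyldimethylsilyloxy)-3-methoxyphenyl]dihydrofuran-2(3H)-one
Conditions: TBSCl (2.5 equiv), imidazole (5 equiv), DMF, rt
Reagents that add atoms: tert-butyldimethylsilyl chloride, CC(C)(C)[Si](C)(C)Cl
Why: Imidazole-promoted silylation caps the phenol and the primary alcohol together, which prevents translactonisation by a C7 alkoxide and phenoxide formation in the enolate step.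

Step 8
Reactants: 11 bis-silyl lactone; 12 4-(benzyloxy)-3-methoxybenzaldehyde (O-benzylvanillin)
Product: 15 (3E,4S,5R)-3-[4-(benzyloxy)-3-methoxybenzylidene]-4-[(tert-butyldimethylsilyloxy)methyl]-5-[4-(tert-butyldimethylsilyloxy)-3-methoxyphenyl]dihydrofuran-2(3H)-one, via aldol adduct 13 (not isolated), via mesylate 14 (not isolated)
Conditions: LiN(SiMe3)2 (1.1 equiv), THF, −78 °C; 12; MsCl (1.5 equiv), −78 → 0 °C; DBU (3 equiv), 0 °C → rt
Reagents that add atoms: none
Why: Aldol condensation: the lithium lactone enolate, which has no β-leaving group, adds to the aldehyde, the aldolate is mesylated in the flask and E1cB elimination with DBU gives the conjugated benzylidene lactone (E expected as the more stable isomer), so the aldol diastereomers converge while C4 and C5 are untouched provided exposure to DBU is kept short.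

Step 9
Reactants: 15 benzylidene lactone
Product: 17 (3S,4S,5R)-4-[(tert-butyldimethylsilyloxy)methyl]-5-[4-(tert-butyldimethylsilyloxy)-3-methoxyphenyl]-3-(4-hydroxy-3-methoxybenzyl)dihydrofuran-2(3H)-one, via saturated benzyl ether 16 (not isolated)
Conditions: H2 (1 atm), 10% Pd/C, EtOAc, rt
Reagents that add atoms: none
Why: Heterogeneous catalytic hydrogenation should deliver hydrogen to C3 from the face opposite the adjacent C4 silyloxymethyl group, which places the new benzyl group cis to C7 (3S) whichever alkene isomer is present, and the same catalyst hydrogenolyses the phenolic benzyl ether, while the neutral solvent and low pressure are chosen to spare the benzylic C5–O1 bond and the silyl ethers.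

Step 10
Reactants: 17 bis-silyl ether
Product: 18 (3S,4S,5R)-5-(4-hydroxy-3-methoxyphenyl)-3-(4-hydroxy-3-methoxybenzyl)-4-(hydroxymethyl)dihydrofuran-2(3H)-one (CNP0329106.3)
Conditions: Bu4NF (3 equiv), AcOH (3 equiv), THF, 0 °C → rt
Reagents that add atoms: none
Why: Fluoride-mediated desilylation cleaves the aryl and the primary alkyl silyl ether, and buffering with acetic acid keeps the medium non-basic so that the epimerisable cis C3 centre is not equilibrated and the freed C7 hydroxyl does not translactonise.

**Compound list**

1 | furan | c1ccoc1 | starting material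
2 | 4-acetoxy-3-methoxybenzaldehyde (vanillin acetate) | COc1cc(C=O)ccc1OC(C)=O | starting material
3 | rac-(1R,5S,6R)-6-(4-acetoxy-3-methoxyphenyl)-2,7-dioxabicyclo[3.2.0]hept-3-ene, aryl exo | C1=CO[C@@H]2O[C@@H](c3ccc(OC(C)=O)c(OC)c3)[C@H]12 | intermediate
4 | rac-(2R,3S)-2-(4-acetoxy-3-methoxyphenyl)-5-hydroxytetrahydrofuran-3-carbaldehyde, 4,5-cis lactol aldehyde (anomer mixture, in equilibrium with the open hydroxy dialdehyde) | O=C[C@H]1CC(O)O[C@H]1c1ccc(OC(C)=O)c(OC)c1 | intermediate
5 | rac-(2R,3R)-2-(4-acetoxy-3-methoxyphenyl)-5-hydroxytetrahydrofuran-3-carbaldehyde, 4,5-trans lactol aldehyde (anomer mixture) | O=C[C@@H]1CC(O)O[C@H]1c1ccc(OC(C)=O)c(OC)c1 | intermediate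
6 | rac-(2R,3R)-2-(4-acetoxy-3-methoxyphenyl)-5-oxotetrahydrofuran-3-carboxylic acid (trans) | OC(=O)[C@@H]1CC(=O)O[C@H]1c1ccc(OC(C)=O)c(OC)c1 | intermediate
7 | rac-(2R,3R)-2-(4-hydroxy-3-methoxyphenyl)-5-oxotetrahydrofuran-3-carboxylic acid (trans) | OC(=O)[C@@H]1CC(=O)O[C@H]1c1ccc(O)c(OC)c1 | intermediate
8 | 1-phenylethylammonium (2R,3R)-2-(4-hydroxy-3-methoxyphenyl)-5-oxotetrahydrofuran-3-carboxylate (single diastereomer; amine drawn without its configuration here and in step 5) | CC([NH3+])c1ccccc1.[O-]C(=O)[C@@H]1CC(=O)O[C@H]1c1ccc(O)c(OC)c1 | intermediate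
9 | (2R,3R)-2-(4-hydroxy-3-methoxyphenyl)-5-oxotetrahydrofuran-3-carboxylic acid (single enantiomer) | OC(=O)[C@@H]1CC(=O)O[C@H]1c1ccc(O)c(OC)c1 | intermediate
10 | (4S,5R)-5-(4-hydroxy-3-methoxyphenyl)-4-(hydroxymethyl)dihydrofuran-2(3H)-one | OC[C@@H]1CC(=O)O[C@H]1c1ccc(O)c(OC)c1 | intermediate
11 | (4S,5R)-4-[(tert-butyldimethylsilyloxy)methyl]-5-[4-(tert-butyldimethylsilyloxy)-3-methoxyphenyl]dihydrofuran-2(3H)-one | CC(C)(C)[Si](C)(C)OC[C@@H]1CC(=O)O[C@H]1c1ccc(O[Si](C)(C)C(C)(C)C)c(OC)c1 | intermediate
12 | 4-(benzyloxy)-3-methoxybenzaldehyde (O-benzylvanillin) | COc1cc(C=O)ccc1OCc1ccccc1 | starting material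
13 | aldol adduct of 11 and 12 (lithium alkoxide in the flask, neutral form shown; mixture at C3 and the carbinol carbon, 4S,5R fixed) | COc1cc(C(O)C2C(=O)O[C@@H](c3ccc(O[Si](C)(C)C(C)(C)C)c(OC)c3)[C@@H]2CO[Si](C)(C)C(C)(C)C)ccc1OCc1ccccc1 | intermediate
14 | methanesulfonate of 13 | COc1cc(C(OS(C)(=O)=O)C2C(=O)O[C@@H](c3ccc(O[Si](C)(C)C(C)(C)C)c(OC)c3)[C@@H]2CO[Si](C)(C)C(C)(C)C)ccc1OCc1ccccc1 | intermediate
15 | (3E,4S,5R)-3-[4-(benzyloxy)-3-methoxybenzylidene]-4-[(tert-butyldimethylsilyloxy)methyl]-5-[4-(tert-butyldimethylsilyloxy)-3-methoxyphenyl]dihydrofuran-2(3H)-one | COc1cc(/C=C2/C(=O)O[C@@H](c3ccc(O[Si](C)(C)C(C)(C)C)c(OC)c3)[C@@H]2CO[Si](C)(C)C(C)(C)C)ccc1OCc1ccccc1 | intermediate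
16 | (3S,4S,5R)-3-[4-(benzyloxy)-3-methoxybenzyl]-4-[(tert-butyldimethylsilyloxy)methyl]-5-[4-(tert-butyldimethylsilyloxy)-3-methoxyphenyl]dihydrofuran-2(3H)-one | COc1cc(C[C@@H]2C(=O)O[C@@H](c3ccc(O[Si](C)(C)C(C)(C)C)c(OC)c3)[C@@H]2CO[Si](C)(C)C(C)(C)C)ccc1OCc1ccccc1 | intermediate
17 | (3S,4S,5R)-4-[(tert-butyldimethylsilyloxy)methyl]-5-[4-(tert-butyldimethylsilyloxy)-3-methoxyphenyl]-3-(4-hydroxy-3-methoxybenzyl)dihydrofuran-2(3H)-one | COc1cc(C[C@@H]2C(=O)O[C@@H](c3ccc(O[Si](C)(C)C(C)(C)C)c(OC)c3)[C@@H]2CO[Si](C)(C)C(C)(C)C)ccc1O | intermediate
18 | (3S,4S,5R)-5-(4-hydroxy-3-methoxyphenyl)-3-(4-hydroxy-3-methoxybenzyl)-4-(hydroxymethyl)dihydrofuran-2(3H)-one | COc1cc(C[C@@H]2C(=O)O[C@@H](c3ccc(O)c(OC)c3)[C@@H]2CO)ccc1O | target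

**Step count**

Total: 10 steps. Longest linear sequence: 10 steps (1 and 2 to 18); 12 is purchased.

**Steps most likely to fail**

Step 1. The photocycloaddition may be inefficient because the triplet of the dioxygenated aldehyde has partial π,π* character, and photo-Fries cleavage of the aryl ester or a second addition to the enol ether may compete. The fallback sets out from 2 and replaces the photochemistry by the ZnCl2/Et3N-promoted condensation of 2 with succinic anhydride in CH2Cl2 at room temperature. In this aldol–lactonisation the zinc enolate of the anhydride adds to the aldehyde and the alkoxide closes onto the anhydride carbonyl. The paraconic acid forms directly, trans-enriched after equilibration and crystallisation, and the route is rejoined at 6. No compound outside the list is made (F0).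

Step 2. During the base equilibration the enol or enolate at C4 may expel the C5 oxygen (aldol dehydration to the arylidene dialdehyde), or the epimerisation may stall short of the trans isomer. The fallback sets out from 4, taken on without base treatment, and corrects C5 instead of C4. Oxidation with CrO3/H2SO4 in acetone should give rac-(2R,3S)-2-(4-acetoxy-3-methoxyphenyl)-5-oxotetrahydrofuran-3-carboxylic acid F1. Saponification with LiOH then gives the cis phenol acid rac-(2R,3S)-2-(4-hydroxy-3-methoxyphenyl)-5-oxotetrahydrofuran-3-carboxylic acid F2. Warming F2 in CF3CO2H ionises the benzylic C5–O1 bond reversibly, assisted by the para hydroxyl, and reclosure should settle on the more stable trans lactone. Inversion at C5 in the racemic series gives the same racemate, so the route is rejoined at 7.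

Step 5. The two diastereomeric salts may co-crystallise or oil out, so that crystallisation brings no enrichment. The fallback sets out from 7 and moves the separation to a neutral intermediate. The racemic acid is reduced with BH3·SMe2 to the racemic hydroxymethyl lactone F3, which is silylated with TBSCl/imidazole to the racemic bis-silyl lactone F4. The enantiomers of F4 are then separated by preparative chromatography on a chiral stationary phase (amylose tris(3,5-dimethylphenylcarbamate), CO2/iPrOH). The (4S,5R) antipode is identified by chiroptical comparison after carrying a sample through to 18, and the route is rejoined at 11.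

Further compounds
F0 | step 1 | none | none
F1 | step 2 | rac-(2R,3S)-2-(4-acetoxy-3-methoxyphenyl)-5-oxotetrahydrofuran-3-carboxylic acid (cis) | OC(=O)[C@H]1CC(=O)O[C@H]1c1ccc(OC(C)=O)c(OC)c1
F2 | step 2 | rac-(2R,3S)-2-(4-hydroxy-3-methoxyphenyl)-5-oxotetrahydrofuran-3-carboxylic acid (cis) | OC(=O)[C@H]1CC(=O)O[C@H]1c1ccc(O)c(OC)c1
F3 | step 5 | rac-(4S,5R)-5-(4-hydroxy-3-methoxyphenyl)-4-(hydroxymethyl)dihydrofuran-2(3H)-one (racemate of 10) | OC[C@@H]1CC(=O)O[C@H]1c1ccc(O)c(OC)c1
F4 | step 5 | rac-(4S,5R)-4-[(tert-butyldimethylsilyloxy)methyl]-5-[4-(tert-butyldimethylsilyloxy)-3-methoxyphenyl]dihydrofuran-2(3H)-one (racemate of 11) | CC(C)(C)[Si](C)(C)OC[C@@H]1CC(=O)O[C@H]1c1ccc(O[Si](C)(C)C(C)(C)C)c(OC)c1
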